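**Retrosynthetic overview**
1. Endgame from the bicyclic keto ester 24: C8 ketone to the equatorial 8α-alcohol, Mannich methylenation of the C11–C12 ester, exchange of the C6 silyl ether for the angelate, desilylation.
2. Key disconnection: C4–C5 and C9–C10 of the trans-decalin are formed in one Lewis acid cascade from the open-chain keto enol silane 22; ring A closes first, ring B second.
3. The strategy rests on the row C4 (tertiary carbinol) – C5/C10 (trans fusion, quaternary C10 methyl) – C8 (oxygen) of rings A and B, which along one chain is a methyl ketone, an E-trisubstituted alkene and an enol ether. The C4 and C6 oxygens end up syn across C5, so one aluminium centre can hold both.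
4. Chain assembly: C6–C7 by Evans syn-aldol of a succinate imide with the (E)-enal 10; 10 comes from a Noyori-reduced silyl ynone by carboalumination and formylation.
5. C4 is carried as a Weinreb amide and becomes the methyl ketone only after the C8 enol silane is in place, so the two methyl ketones never coexist. C6 carries a triethylsilyl (TES) ether and C1 a tert-butyldimethylsilyl (TBS) ether, so that C6 can be unveiled alone.

Key step: step 15

Remark: C1–C15 are the eudesmane locants of the target and are used for open-chain compounds too; the SMILES is read as methyl 6α-angeloyloxy-1β,4α,8α-trihydroxy-5α-eudesm-11(13)-en-12-oate (5α-H, 10β-CH3, 7β side chain).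

**Route**

Step 1
Reactants: 1 methyl 4-chloro-4-oxobutanoate; 2 ethynyltrimethylsilane
Product: 3 methyl 4-oxo-6-(trimethylsilyl)hex-5-ynoate
Conditions: PdCl2(PPh3)2 (2 mol%), CuI (4 mol%), Et3N, THF, rt
Reagents that add atoms: none
Why: Acyl Sonogashira coupling of an acid chloride with a terminal alkyne gives the silyl-capped ynone (C1 carbonyl, C10≡C5) without touching the methyl ester that becomes C4.

Step 2
Reactants: 3 methyl 4-oxo-6-(trimethylsilyl)hex-5-ynoate
Product: 4 methyl (4R)-4-hydroxy-6-(trimethylsilyl)hex-5-ynoate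
Conditions: RuCl[(R,R)-TsDPEN](p-cymene) (1 mol%), i-PrOH, rt
Reagents that add atoms: none
Why: Noyori asymmetric transfer hydrogenation of an alkynyl ketone, in which the alkyne takes the place of the aryl group of an aryl ketone, so that the (R,R) catalyst should give the (R)-carbinol at C1.

Step 3
Reactants: 4 methyl (4R)-4-hydroxy-6-(trimethylsilyl)hex-5-ynoate
Product: 5 (4R)-4-hydroxy-N-methoxy-N-methyl-6-(trimethylsilyl)hex-5-ynamide
Conditions: MeNH(OMe)·HCl, AlMe3, CH2Cl2, 0 °C to rt
Reagents that add atoms: N,O-dimethylhydroxylamine hydrochloride, CNOC.Cl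
Why: Weinreb aminolysis with the aluminium amide converts the ester (and any γ-lactone that 4 has formed) into the N-methoxy-N-methylamide, the masked form in which C4 survives every later base and cuprate.

Step 4
Reactants: 5 (4R)-4-hydroxy-N-methoxy-N-methyl-6-(trimethylsilyl)hex-5-ynamide
Product: 6 (4R)-4-[(tert-butyldimethylsilyl)oxy]-N-methoxy-N-methyl-6-(trimethylsilyl)hex-5-ynamide
Conditions: TBSCl, imidazole, DMF, rt
Reagents that add atoms: tert-butyldimethylsilyl chloride, CC(C)(C)[Si](C)(C)Cl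
Why: Silylation of the secondary alcohol with TBSCl/imidazole blocks relactonisation of the γ-hydroxy amide and installs the C1 protecting group that is kept to the last step.

Step 5
Reactants: 6 (4R)-4-[(tert-butyldimethylsilyl)oxy]-N-methoxy-N-methyl-6-(trimethylsilyl)hex-5-ynamide
Product: 7 (4R)-4-[(tert-butyldimethylsilyl)oxy]-N-methoxy-N-methylhex-5-ynamide
Conditions: K2CO3 (0.2 equiv), MeOH, 0 °C to rt
Reagents that add atoms: none
Why: Carbonate-catalysed methanolysis cleaves only the alkynyl C–Si bond, leaving the silyl ether and the amide, and frees the terminal alkyne needed for carbometalation.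

Step 6
Reactants: 7 (4R)-4-[(tert-butyldimethylsilyl)oxy]-N-methoxy-N-methylhex-5-ynamide
Product: 9 (4R,5E)-4-[(tert-butyldimethylsilyl)oxy]-6-iodo-N-methoxy-N,5-dimethylhex-5-enamide, via alkenyldimethylalane 8 (not isolated)
Conditions: AlMe3 (3.5 equiv), Cp2ZrCl2 (0.25 equiv), CH2Cl2, 0 °C to rt; then I2, THF, −30 °C
Reagents that add atoms: trimethylaluminium, C[Al](C)C; iodine, II
Why: Negishi zirconium-catalysed carboalumination adds CH3 (C14) and aluminium syn across the terminal alkyne with aluminium on C5, and iodinolysis with retention fixes the E geometry of the future C5=C10 alkene (C1 trans to iodine).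

Step 7
Reactants: 9 (4R,5E)-4-[(tert-butyldimethylsilyl)oxy]-6-iodo-N-methoxy-N,5-dimethylhex-5-enamide
Product: 10 (4R,5E)-4-[(tert-butyldimethylsilyl)oxy]-N-methoxy-N,5-dimethyl-7-oxohept-5-enamide
Conditions: Pd(PPh3)4 (5 mol%), CO (1 atm), Bu3SnH (slow addition), THF, 50 °C
Reagents that add atoms: carbon monoxide, [C-]#[O+]
Why: Palladium-catalysed reductive carbonylation (formylation) of an alkenyl iodide introduces C6 with retention of the double-bond geometry and, unlike a lithiation/DMF sequence, is compatible with the Weinreb amide.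

Step 8
Reactants: 11 (4S)-4-benzyl-1,3-oxazolidin-2-one; 1 methyl 4-chloro-4-oxobutanoate
Product: 12 methyl 4-[(4S)-4-benzyl-2-oxo-1,3-oxazolidin-3-yl]-4-oxobutanoate
Conditions: Et3N, DMAP (10 mol%), CH2Cl2, 0 °C to rt
Reagents that add atoms: none
Why: DMAP-catalysed N-acylation of the oxazolidinone auxiliary with the acid chloride gives the succinate imide whose imide carbonyl becomes C8 and whose α-CH2 becomes C7.

Step 9
Reactants: 12 methyl 4-[(4S)-4-benzyl-2-oxo-1,3-oxazolidin-3-yl]-4-oxobutanoate; 10 (4R,5E)-4-[(tert-butyldimethylsilyl)oxy]-N-methoxy-N,5-dimethyl-7-oxohept-5-enamide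
Product: 15 methyl (3S,4R,5E,7R)-3-[(4S)-4-benzyl-2-oxo-1,3-oxazolidine-3-carbonyl]-7-[(tert-butyldimethylsilyl)oxy]-4-hydroxy-10-[methoxy(methyl)amino]-6-methyl-10-oxodec-5-enoate (eudesmane locants 1R,6R,7S), via boron enolate 13 (not isolated), via boron aldolate 14 (not isolated)
Conditions: Bu2BOTf, i-Pr2NEt, CH2Cl2, −78 to 0 °C; then 10, −78 to 0 °C; then aq. NaH2PO4/Na2HPO4 (pH 7), MeOH, H2O2, 0 °C
Reagents that add atoms: none
Why: Evans syn-aldol reaction, in which the Z-dibutylboron enolate adds to the enal through a Zimmerman–Traxler chair on the enolate face away from the benzyl group and so sets (6R,7S) with the 6-hydroxyl and the C7 acetate arm syn; the adduct is silylated at once because a free γ-hydroxy ester can lactonise.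

Step 10
Reactants: 15 syn-aldol adduct (free 6-OH)
Product: 16 methyl (3S,4R,5E,7R)-3-[(4S)-4-benzyl-2-oxo-1,3-oxazolidine-3-carbonyl]-7-[(tert-butyldimethylsilyl)oxy]-10-[methoxy(methyl)amino]-6-methyl-10-oxo-4-[(triethylsilyl)oxy]dec-5-enoate
Conditions: TESOTf, 2,6-lutidine, CH2Cl2, −78 °C
Reagents that add atoms: triethylsilyl trifluoromethanesulfonate, CC[Si](CC)(CC)OS(=O)(=O)C(F)(F)F
Why: Silyl triflate/lutidine silylation of the hindered allylic alcohol gives the TES ether, which is more labile than the TBS ethers and marks C6 for later selective unveiling.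

Step 11
Reactants: 16 TES-protected aldol imide
Product: 17 methyl (3S,4R,5E,7R)-7-[(tert-butyldimethylsilyl)oxy]-3-[(ethylsulfanyl)carbonyl]-10-[methoxy(methyl)amino]-6-methyl-10-oxo-4-[(triethylsilyl)oxy]dec-5-enoate
Conditions: EtSH, n-BuLi, THF, 0 °C
Reagents that add atoms: ethanethiol, CCS
Why: Thiolysis of the activated imide by lithium ethanethiolate displaces the oxazolidinone from the C8 carbonyl, which is far more electrophilic than the methyl ester or the Weinreb amide, and gives the S-ethyl thioester without epimerising C7.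

Step 12
Reactants: 17 C8 S-ethyl thioester
Product: 18 methyl (3S,4R,5E,7R)-3-acetyl-7-[(tert-butyldimethylsilyl)oxy]-10-[methoxy(methyl)amino]-6-methyl-10-oxo-4-[(triethylsilyl)oxy]dec-5-enoate
Conditions: Me2CuLi (from CuI and MeLi), Et2O, −78 to −40 °C
Reagents that add atoms: lithium dimethylcuprate, [Li+].C[Cu-]C
Why: Acylation of a lithium dialkylcuprate by a thioester gives the C8 methyl ketone (C9 introduced) and stops there, the methyl ester and the Weinreb amide being inert to the cuprate.

Step 13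
Reactants: 18 C8 methyl ketone
Product: 20 methyl (3S,4R,5E,7R)-7-[(tert-butyldimethylsilyl)oxy]-3-{1-[(tert-butyldimethylsilyl)oxy]ethenyl}-10-[methoxy(methyl)amino]-6-methyl-10-oxo-4-[(triethylsilyl)oxy]dec-5-enoate, via lithium enolate 19 (not isolated)
Conditions: LiN(SiMe3)2, THF, −78 °C; then TBSOTf, −78 °C
Reagents that add atoms: tert-butyldimethylsilyl trifluoromethanesulfonate, CC(C)(C)[Si](C)(C)OS(=O)(=O)C(F)(F)F
Why: Kinetic deprotonation of the methyl ketone at the unhindered C9 methyl (the C7 methine, the ester and the amide react more slowly) and O-silylation give the terminal TBS enol ether, made while C4 is still an amide so that only one methyl ketone is present.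

Step 14
Reactants: 20 C8 enol silane with C4 Weinreb amide
Product: 22 methyl (3S,4R,5E,7R)-7-[(tert-butyldimethylsilyl)oxy]-3-{1-[(tert-butyldimethylsilyl)oxy]ethenyl}-6-methyl-10-oxo-4-[(triethylsilyl)oxy]undec-5-enoate (eudesmane locants 1R,6R,7S), via magnesium hemiaminal chelate 21 (not isolated)
Conditions: MeMgBr (1.5 equiv), THF, −40 to 0 °C; then aq. NaH2PO4/Na2HPO4 (pH 7), 0 °C
Reagents that add atoms: methylmagnesium bromide, C[Mg]Br
Why: Weinreb ketone synthesis, in which the chelated tetrahedral adduct holds until the buffered quench so that the C4 methyl ketone (C15 introduced) appears only after all base is gone, the Weinreb amide reacting faster than the methyl ester and the enol silane being inert to the Grignard reagent.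

Step 15
Reactants: 22 (E)-keto enol silane (C4 methyl ketone, C5=C10 alkene, C8 TBS enol ether, 1-OTBS, 6-OTES)
Product: 24 methyl 1β-[(tert-butyldimethylsilyl)oxy]-4α-hydroxy-8-oxo-6α-[(triethylsilyl)oxy]-13-nor-5α-eudesman-12-oate, via ring A C10 carbocation 23 (not isolated)
Conditions: MeAlCl2 (2.5 equiv), CH2Cl2 (0.005 M), −78 to −40 °C; then Et3N, aq. NaHCO3
Reagents that add atoms: none
Why: Proposed new method: MeAlCl2 binds the C4 ketone oxygen, C5 of the E-alkene adds to C4 and leaves the tertiary C10 cation 23, C9 of the enol silane adds to C10, chloride takes the silyl group to give the C8 ketone, and work-up frees the C4 alcohol. The closest known reactions are MeAlCl2-promoted Prins cyclisations of δ,ε-unsaturated ketones and epoxide- or acetal-initiated cation–olefin polycyclisations that end at a silyl enol ether; a ketone initiator combined with an enol silane terminator across an alkene flanked by two allylic silyl ethers is not known. Ring A closes through a chair, 6-endo with respect to the C5=C10 alkene (6-exo-trig at the carbonyl, Markovnikov), and ring B closes through a second chair, 6-endo with respect to the C8=C9 enol ether, onto the C10 cation. C5 and C10 come from anti addition across the E-alkene (trans fusion, 5α-H, 10β-CH3), their absolute sense from the chair–chair fold that keeps the C1 silyl ether, the C6 silyl ether and the C7 acetate arm equatorial, and C4 from the aluminium-bound oxygen taking the equatorial site next to the C6 oxygen, where excess MeAlCl2, a Lewis acid that can chelate even silyl ether oxygens as a cationic aluminium centre, can bridge O4 and O6 so that C15 goes axial. The step needs ring closure to outrun intermolecular Mukaiyama aldol addition, ionisation of the allylic silyl ethers and a 1,2-hydride shift from C1 to C10, for which high dilution, −78 °C and the enol ether held over C10 by the chair of ring A are relied on. The electron-poor alkene and the orientation at C4 are the two open points.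

Step 16
Reactants: 24 bicyclic 8-ketone
Product: 25 methyl 1β-[(tert-butyldimethylsilyl)oxy]-4α,8α-dihydroxy-6α-[(triethylsilyl)oxy]-13-nor-5α-eudesman-12-oate
Conditions: SmI2 (2.5 equiv), H2O, THF, 0 °C
Reagents that add atoms: none
Why: Single-electron ketone reduction by SmI2/H2O runs through the ketyl and a carbanion that is protonated on carbon from the axial side, as in dissolving-metal reductions, and should give the equatorial 8α-alcohol (a hydride reagent would attack from the α face, away from the axial C10 methyl, and give 8β), while the methyl ester is not reduced in the absence of an amine.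

Step 17
Reactants: 25 8α-alcohol
Product: 26 methyl 1β,8α-bis[(tert-butyldimethylsilyl)oxy]-4α-hydroxy-6α-[(triethylsilyl)oxy]-13-nor-5α-eudesman-12-oate
Conditions: TBSCl, imidazole, DMF, 35 °C
Reagents that add atoms: tert-butyldimethylsilyl chloride, CC(C)(C)[Si](C)(C)Cl
Why: Silylation of the secondary 8α-alcohol (the tertiary C4 alcohol does not react with TBSCl/imidazole) stops lactonisation onto C12 and shields the hydroxyl from the base of the next step.

Step 18
Reactants: 26 C8 TBS ether
Product: 28 methyl 1β,8α-bis[(tert-butyldimethylsilyl)oxy]-13-(dimethylamino)-4α-hydroxy-6α-[(triethylsilyl)oxy]-5α-eudesman-12-oate (both C11 epimers), via lithium ester enolate 27 (not isolated)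
Conditions: LiN(i-Pr)2 (2.3 equiv), THF, −78 °C; then CH2=NMe2+ I−, −78 to 0 °C
Reagents that add atoms: N,N-dimethylmethyleneiminium iodide, C=[N+](C)C.[I-]
Why: Mannich alkylation of the ester enolate (one further equivalent of base is taken up by the C4 hydroxyl) with the iminium salt puts the future C13 on C11, whose configuration is of no consequence.

Step 19
Reactants: 28 Mannich base
Product: 30 methyl 1β,8α-bis[(tert-butyldimethylsilyl)oxy]-4α-hydroxy-6α-[(triethylsilyl)oxy]-5α-eudesm-11(13)-en-12-oate, via trimethylammonium iodide 29 (not isolated)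
Conditions: MeI, MeOH, rt; then DBU, CH2Cl2, rt
Reagents that add atoms: none
Why: Quaternisation of the amine and base-induced β-elimination of trimethylamine (Hofmann-type elimination) give the α-methylene ester C11=C13.

Step 20
Reactants: 30 α-methylene ester with 6-OTES
Product: 31 methyl 1β,8α-bis[(tert-butyldimethylsilyl)oxy]-4α,6α-dihydroxy-5α-eudesm-11(13)-en-12-oate
Conditions: PPTS (10 mol%), MeOH/CH2Cl2, 0 °C
Reagents that add atoms: none
Why: Mild acid methanolysis cleaves the TES ether much faster than the secondary TBS ethers and so frees only the 6α-hydroxyl.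

Step 21
Reactants: 31 6α-alcohol; 32 angelic acid [(Z)-2-methylbut-2-enoic acid]
Product: 34 methyl 6α-(angeloyloxy)-1β,8α-bis[(tert-butyldimethylsilyl)oxy]-4α-hydroxy-5α-eudesm-11(13)-en-12-oate, via angelic 2,4,6-trichlorobenzoic anhydride 33 (not isolated)
Conditions: 32, 2,4,6-Cl3C6H2COCl, Et3N, toluene, rt; then 31, toluene, 80 °C
Reagents that add atoms: none
Why: Yamaguchi-type esterification through the 2,4,6-trichlorobenzoyl mixed anhydride without a nucleophilic catalyst acylates the secondary 6α-hydroxyl (the tertiary C4 hydroxyl is inert) and avoids the addition–elimination pathway that turns angelates into tiglates.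

Step 22
Reactants: 34 bis-TBS angelate
Product: 35 methyl 6α-(angeloyloxy)-1β,4α,8α-trihydroxy-5α-eudesm-11(13)-en-12-oate (CNP0136844.1)
Conditions: HF·pyridine, pyridine, THF, 0 °C to rt
Reagents that add atoms: none
Why: Fluoride-mediated desilylation under buffered, non-basic conditions removes both TBS ethers without acyl migration, angelate isomerisation or lactonisation of the 8α-hydroxy ester.

**Compound list**

1 | methyl 4-chloro-4-oxobutanoate | COC(=O)CCC(Cl)=O | starting material
2 | ethynyltrimethylsilane | C#C[Si](C)(C)C | starting material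
3 | methyl 4-oxo-6-(trimethylsilyl)hex-5-ynoate | COC(=O)CCC(=O)C#C[Si](C)(C)C | intermediate
4 | methyl (4R)-4-hydroxy-6-(trimethylsilyl)hex-5-ynoate | COC(=O)CC[C@@H](O)C#C[Si](C)(C)C | intermediate
5 | (4R)-4-hydroxy-N-methoxy-N-methyl-6-(trimethylsilyl)hex-5-ynamide | CON(C)C(=O)CC[C@@H](O)C#C[Si](C)(C)C | intermediate
6 | (4R)-4-[(tert-butyldimethylsilyl)oxy]-N-methoxy-N-methyl-6-(trimethylsilyl)hex-5-ynamide | CON(C)C(=O)CC[C@@H](O[Si](C)(C)C(C)(C)C)C#C[Si](C)(C)C | intermediate
7 | (4R)-4-[(tert-butyldimethylsilyl)oxy]-N-methoxy-N-methylhex-5-ynamide | CON(C)C(=O)CC[C@@H](O[Si](C)(C)C(C)(C)C)C#C | intermediate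
8 | (E)-alkenyldimethylalane from 7 (CH3 on C10, AlMe2 on C5) | CON(C)C(=O)CC[C@@H](O[Si](C)(C)C(C)(C)C)/C(C)=C/[Al](C)C | intermediate
9 | (4R,5E)-4-[(tert-butyldimethylsilyl)oxy]-6-iodo-N-methoxy-N,5-dimethylhex-5-enamide | CON(C)C(=O)CC[C@@H](O[Si](C)(C)C(C)(C)C)/C(C)=C/I | intermediate
10 | (4R,5E)-4-[(tert-butyldimethylsilyl)oxy]-N-methoxy-N,5-dimethyl-7-oxohept-5-enamide | CON(C)C(=O)CC[C@@H](O[Si](C)(C)C(C)(C)C)/C(C)=C/C=O | intermediate
11 | (4S)-4-benzyl-1,3-oxazolidin-2-one | O=C1N[C@@H](Cc2ccccc2)CO1 | starting material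
12 | methyl 4-[(4S)-4-benzyl-2-oxo-1,3-oxazolidin-3-yl]-4-oxobutanoate | COC(=O)CCC(=O)N1[C@@H](Cc2ccccc2)COC1=O | intermediate
13 | (Z)-dibutylboron enolate of 12 | COC(=O)C/C=C(\OB(CCCC)CCCC)N1[C@@H](Cc2ccccc2)COC1=O | intermediate
14 | dibutylboron aldolate of 15 | CON(C)C(=O)CC[C@@H](O[Si](C)(C)C(C)(C)C)/C(C)=C/[C@@H](OB(CCCC)CCCC)[C@H](CC(=O)OC)C(=O)N1[C@@H](Cc2ccccc2)COC1=O | intermediate
15 | syn-aldol adduct (1R,6R,7S): C8 imide, 6-OH, 1-OTBS, C4 Weinreb amide, C12 methyl ester | CON(C)C(=O)CC[C@@H](O[Si](C)(C)C(C)(C)C)/C(C)=C/[C@@H](O)[C@H](CC(=O)OC)C(=O)N1[C@@H](Cc2ccccc2)COC1=O | intermediate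
16 | 6-O-TES ether of 15 | CON(C)C(=O)CC[C@@H](O[Si](C)(C)C(C)(C)C)/C(C)=C/[C@@H](O[Si](CC)(CC)CC)[C@H](CC(=O)OC)C(=O)N1[C@@H](Cc2ccccc2)COC1=O | intermediate
17 | C8 S-ethyl thioester (1R,6R,7S) | CON(C)C(=O)CC[C@@H](O[Si](C)(C)C(C)(C)C)/C(C)=C/[C@@H](O[Si](CC)(CC)CC)[C@H](CC(=O)OC)C(=O)SCC | intermediate
18 | C8 methyl ketone (1R,6R,7S) | CON(C)C(=O)CC[C@@H](O[Si](C)(C)C(C)(C)C)/C(C)=C/[C@@H](O[Si](CC)(CC)CC)[C@H](CC(=O)OC)C(C)=O | intermediate
19 | lithium enolate of 18 (C8–O–Li, C8=C9) | CON(C)C(=O)CC[C@@H](O[Si](C)(C)C(C)(C)C)/C(C)=C/[C@@H](O[Si](CC)(CC)CC)[C@H](CC(=O)OC)C(=C)O[Li] | intermediate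
20 | C8 TBS enol ether with C4 Weinreb amide (1R,6R,7S) | CON(C)C(=O)CC[C@@H](O[Si](C)(C)C(C)(C)C)/C(C)=C/[C@@H](O[Si](CC)(CC)CC)[C@H](CC(=O)OC)C(O[Si](C)(C)C(C)(C)C)=C | intermediate
21 | bromomagnesium hemiaminal chelate at C4 from 20 | CC(O[Mg]Br)(N(C)OC)CC[C@@H](O[Si](C)(C)C(C)(C)C)/C(C)=C/[C@@H](O[Si](CC)(CC)CC)[C@H](CC(=O)OC)C(O[Si](C)(C)C(C)(C)C)=C | intermediate
22 | (E)-keto enol silane, key-step precursor (1R,6R,7S; C4 methyl ketone, 1-OTBS, 6-OTES, C8 TBS enol ether) | CC(=O)CC[C@@H](O[Si](C)(C)C(C)(C)C)/C(C)=C/[C@@H](O[Si](CC)(CC)CC)[C@H](CC(=O)OC)C(O[Si](C)(C)C(C)(C)C)=C | intermediate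
23 | ring A C10 carbocation with C4 aluminate alkoxide | C[Al-](Cl)(Cl)O[C@]1(C)CC[C@@H](O[Si](C)(C)C(C)(C)C)[C+](C)[C@H]1[C@@H](O[Si](CC)(CC)CC)[C@H](CC(=O)OC)C(O[Si](C)(C)C(C)(C)C)=C | intermediate
24 | methyl 1β-[(tert-butyldimethylsilyl)oxy]-4α-hydroxy-8-oxo-6α-[(triethylsilyl)oxy]-13-nor-5α-eudesman-12-oate | COC(=O)C[C@H]1[C@H](O[Si](CC)(CC)CC)[C@@H]2[C@@](C)(CC1=O)[C@H](O[Si](C)(C)C(C)(C)C)CC[C@@]2(C)O | intermediate
25 | methyl 1β-[(tert-butyldimethylsilyl)oxy]-4α,8α-dihydroxy-6α-[(triethylsilyl)oxy]-13-nor-5α-eudesman-12-oate | COC(=O)C[C@H]1[C@H](O[Si](CC)(CC)CC)[C@@H]2[C@@](C)(C[C@@H]1O)[C@H](O[Si](C)(C)C(C)(C)C)CC[C@@]2(C)O | intermediate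
26 | methyl 1β,8α-bis[(tert-butyldimethylsilyl)oxy]-4α-hydroxy-6α-[(triethylsilyl)oxy]-13-nor-5α-eudesman-12-oate | COC(=O)C[C@H]1[C@H](O[Si](CC)(CC)CC)[C@@H]2[C@@](C)(C[C@@H]1O[Si](C)(C)C(C)(C)C)[C@H](O[Si](C)(C)C(C)(C)C)CC[C@@]2(C)O | intermediate
27 | lithium ester enolate (and C4 lithium alkoxide) of 26 | COC(O[Li])=C[C@H]1[C@H](O[Si](CC)(CC)CC)[C@@H]2[C@@](C)(C[C@@H]1O[Si](C)(C)C(C)(C)C)[C@H](O[Si](C)(C)C(C)(C)C)CC[C@@]2(C)O[Li] | intermediate
28 | methyl 1β,8α-bis[(tert-butyldimethylsilyl)oxy]-13-(dimethylamino)-4α-hydroxy-6α-[(triethylsilyl)oxy]-5α-eudesman-12-oate (C11 epimers) | COC(=O)C(CN(C)C)[C@H]1[C@H](O[Si](CC)(CC)CC)[C@@H]2[C@@](C)(C[C@@H]1O[Si](C)(C)C(C)(C)C)[C@H](O[Si](C)(C)C(C)(C)C)CC[C@@]2(C)O | intermediate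
29 | trimethylammonium iodide of 28 | COC(=O)C(C[N+](C)(C)C)[C@H]1[C@H](O[Si](CC)(CC)CC)[C@@H]2[C@@](C)(C[C@@H]1O[Si](C)(C)C(C)(C)C)[C@H](O[Si](C)(C)C(C)(C)C)CC[C@@]2(C)O.[I-] | intermediate
30 | methyl 1β,8α-bis[(tert-butyldimethylsilyl)oxy]-4α-hydroxy-6α-[(triethylsilyl)oxy]-5α-eudesm-11(13)-en-12-oate | C=C(C(=O)OC)[C@H]1[C@H](O[Si](CC)(CC)CC)[C@@H]2[C@@](C)(C[C@@H]1O[Si](C)(C)C(C)(C)C)[C@H](O[Si](C)(C)C(C)(C)C)CC[C@@]2(C)O | intermediate
31 | methyl 1β,8α-bis[(tert-butyldimethylsilyl)oxy]-4α,6α-dihydroxy-5α-eudesm-11(13)-en-12-oate | C=C(C(=O)OC)[C@H]1[C@H](O)[C@@H]2[C@@](C)(C[C@@H]1O[Si](C)(C)C(C)(C)C)[C@H](O[Si](C)(C)C(C)(C)C)CC[C@@]2(C)O | intermediate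
32 | angelic acid, (Z)-2-methylbut-2-enoic acid | C/C=C(/C)C(=O)O | starting material
33 | angelic 2,4,6-trichlorobenzoic anhydride | C/C=C(/C)C(=O)OC(=O)c1c(Cl)cc(Cl)cc1Cl | intermediate
34 | methyl 6α-(angeloyloxy)-1β,8α-bis[(tert-butyldimethylsilyl)oxy]-4α-hydroxy-5α-eudesm-11(13)-en-12-oate | C=C(C(=O)OC)[C@H]1[C@H](OC(=O)/C(C)=C\C)[C@@H]2[C@@](C)(C[C@@H]1O[Si](C)(C)C(C)(C)C)[C@H](O[Si](C)(C)C(C)(C)C)CC[C@@]2(C)O | intermediate
35 | methyl 6α-(angeloyloxy)-1β,4α,8α-trihydroxy-5α-eudesm-11(13)-en-12-oate (CNP0136844.1) | C=C(C(=O)OC)[C@H]1[C@H](OC(=O)/C(C)=C\C)[C@@H]2[C@@](C)(C[C@@H]1O)[C@H](O)CC[C@@]2(C)O | target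

**Step count and risks**

Total step count: 22. Longest linear sequence: 21 steps (steps 1–7 and 9–22, from 1).

The three steps most likely to fail:

Step 15 (key step, new method). Four processes can take over: the alkene, made electron-poor by two allylic oxygens, may react more slowly than the enol silane of one molecule adds to the aluminium-bound ketone of another; the allylic C6–O bond may ionise once aluminium sits on O6; the C10 cation may take a hydride from C1 before C9 arrives; or the ketone may close with its oxygen axial and give the C4 epimer. The fallback changes the initiator to an oxocarbenium ion, the established trigger of acetal-type cation–olefin cyclisations, which is a stronger electrophile than a ketone–aluminium complex. It sets out from 22: benzyloxytrimethylsilane and TMSOTf in CH2Cl2 at −78 °C convert the C4 ketone in the flask into its O-benzyl oxocarbenium ion (as in reductive etherification of ketones), and cyclisation with the same enol silane terminator should give the C4 benzyl ether of the bicyclic ketone F1. Hydrogenolysis of the tertiary benzyl ether (H2, Pd(OH)2/C, EtOAc; no alkene is left in the molecule) comes back to the route at 24.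

Step 16. Protonation of the ketyl-derived carbanion may not favour the equatorial alcohol, so that epimer mixtures form, and the 8-alkoxide may close onto the C12 ester. The fallback sets the centre by inversion instead. It sets out from 24: LiBH(s-Bu)3 in THF at −78 °C attacks from the open α face, and quenching with AcOH at −78 °C (to prevent closure to the cis-lactone) should give the axial 8β-alcohol F2. Mitsunobu inversion (4-nitrobenzoic acid, PPh3, DIAD, toluene, 0 °C) gives the 8α-(4-nitrobenzoate) F3, and brief methanolysis (K2CO3, MeOH, 0 °C) comes back to the route at 25.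

Step 21. Acylation of the hindered 6α-hydroxyl, which is hydrogen-bonded to the C4 hydroxyl, may be slow, so that angelate-to-tiglate isomerisation of the activated acid or closure of the 6-hydroxyl onto the C12 ester competes. The fallback builds the Z-alkene on the ester instead of transferring it. It sets out from 31: DCC/DMAP esterification with 2-[bis(2,2,2-trifluoroethoxy)phosphoryl]propanoic acid, a saturated acid that cannot isomerise, gives the 6α-phosphonopropanoate F4. Still–Gennari olefination with acetaldehyde (KN(SiMe3)2, 18-crown-6, THF, −78 °C) is Z-selective and comes back to the route at 34.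

Further compounds
F1 | step 15 | methyl 4α-(benzyloxy)-1β-[(tert-butyldimethylsilyl)oxy]-8-oxo-6α-[(triethylsilyl)oxy]-13-nor-5α-eudesman-12-oate | COC(=O)C[C@H]1[C@H](O[Si](CC)(CC)CC)[C@@H]2[C@@](C)(CC1=O)[C@H](O[Si](C)(C)C(C)(C)C)CC[C@@]2(C)OCc1ccccc1
F2 | step 16 | methyl 1β-[(tert-butyldimethylsilyl)oxy]-4α,8β-dihydroxy-6α-[(triethylsilyl)oxy]-13-nor-5α-eudesman-12-oate | COC(=O)C[C@H]1[C@H](O[Si](CC)(CC)CC)[C@@H]2[C@@](C)(C[C@H]1O)[C@H](O[Si](C)(C)C(C)(C)C)CC[C@@]2(C)O
F3 | step 16 | methyl 1β-[(tert-butyldimethylsilyl)oxy]-4α-hydroxy-8α-[(4-nitrobenzoyl)oxy]-6α-[(triethylsilyl)oxy]-13-nor-5α-eudesman-12-oate | COC(=O)C[C@H]1[C@H](O[Si](CC)(CC)CC)[C@@H]2[C@@](C)(C[C@@H]1OC(=O)c1ccc(cc1)[N+](=O)[O-])[C@H](O[Si](C)(C)C(C)(C)C)CC[C@@]2(C)O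
F4 | step 21 | methyl 6α-({2-[bis(2,2,2-trifluoroethoxy)phosphoryl]propanoyl}oxy)-1β,8α-bis[(tert-butyldimethylsilyl)oxy]-4α-hydroxy-5α-eudesm-11(13)-en-12-oate | C=C(C(=O)OC)[C@H]1[C@H](OC(=O)C(C)P(=O)(OCC(F)(F)F)OCC(F)(F)F)[C@@H]2[C@@](C)(C[C@@H]1O[Si](C)(C)C(C)(C)C)[C@H](O[Si](C)(C)C(C)(C)C)CC[C@@]2(C)O
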